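**Plan**

- Labels: ring A is the benzo ring of the dihydrobenzofuran (O1, C2, C3, C4 next to C3a); ring B is the 3,5-dioxygenated ring on C3; ring E is the 2-hydroxy-5-formylphenyl ring; Cd is the seven-ring methine carrying the 4-hydroxyphenyl group; Ca is the methine carrying ring E.
- Enabling feature: Ca is bonded to C4 of ring A, which is meta to both ring A oxygens and so cannot serve as a Friedel–Crafts nucleophile. Ca also carries ring E through the carbon ortho to its phenol oxygen, so Ca can become the electrophilic end of an ortho-quinone methide while C4 reacts as an aryl-metal.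
- Cuts, in retrosynthetic order: the five O–CH3 bonds and the acetal; Ca–C4 (seven-membered ring); ring B–Cd (epoxide opening); C4–B; C2–C3 (carbene C–H insertion); the carbonyl link between rings A and B.
- Forward: rings A and B are joined as a benzophenone, the dihydrofuran ring is closed, C4 is borylated, ring B is alkylated by a stilbene oxide that carries ring E, and the seven-membered ring closes last.
- Stereochemistry: C3 from a chiral dirhodium carboxylate; C2 by acid equilibration to trans; Cd by invertive opening of an S,S-epoxide from Shi epoxidation; Ca by substrate control from Cd in the ring closure.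

Key step: step 15

Assumption: the route is written for the Rh2(PTAD)4 enantiomer that gives the 3S cis-dihydrobenzofuran. The L-fructose-derived Shi ketone is taken to give the S,S-epoxide (its sense with trans-stilbene); if this induction runs the other way, the enantiomeric catalyst is used.

**Route**

Step 1
Reactants: 1 1-bromo-3,5-dimethoxybenzene
Product: 2 2-bromo-4,6-dimethoxybenzaldehyde
Conditions: POCl3, DMF, 0 °C → 90 °C; then aq. NaOAc
Reagents that add atoms: N,N-dimethylformamide CN(C)C=O; water O
Why: Vilsmeier–Haack formylation of this arene goes mainly to the carbon flanked by bromine and methoxy (para to the other methoxy), which gives the substitution pattern needed for ring A.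

Step 2
Reactants: 1 1-bromo-3,5-dimethoxybenzene; 2 2-bromo-4,6-dimethoxybenzaldehyde
Product: 4 (2-bromo-4,6-dimethoxyphenyl)(3,5-dimethoxyphenyl)methanol (racemic), via aryl Grignard reagent 3 (not isolated)
Conditions: Mg, THF, reflux; then 2, THF, 0 °C → rt; aq. NH4Cl
Reagents that add atoms: none
Why: Grignard addition to the aldehyde joins rings A and B; the aryl bromide of 2 does not exchange with an aryl Grignard reagent at this temperature, and the racemic carbinol centre is removed in the next step.

Step 3
Reactants: 4 (2-bromo-4,6-dimethoxyphenyl)(3,5-dimethoxyphenyl)methanol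
Product: 5 (2-bromo-4,6-dimethoxyphenyl)(3,5-dimethoxyphenyl)methanone
Conditions: MnO2, CH2Cl2, rt
Reagents that add atoms: none
Why: MnO2 oxidation of a doubly benzylic alcohol to the benzophenone is a standard benzylic oxidation that leaves the aryl bromide and methyl ethers untouched.

Step 4
Reactants: 5 (2-bromo-4,6-dimethoxyphenyl)(3,5-dimethoxyphenyl)methanone
Product: 6 (2-bromo-6-hydroxy-4-methoxyphenyl)(3,5-dimethoxyphenyl)methanone
Conditions: BCl3, CH2Cl2, −78 °C → 0 °C; then H2O
Reagents that add atoms: none
Why: Chelation-controlled demethylation: only the methoxy group ortho to the carbonyl can form the six-membered boron chelate, so it alone is cleaved and the future furan oxygen is freed.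

Step 5
Reactants: 6 (2-bromo-6-hydroxy-4-methoxyphenyl)(3,5-dimethoxyphenyl)methanone; 7 4-methoxybenzyl chloride
Product: 8 {2-bromo-4-methoxy-6-[(4-methoxybenzyl)oxy]phenyl}(3,5-dimethoxyphenyl)methanone
Conditions: K2CO3, Bu4NI (cat.), DMF, 60 °C
Reagents that add atoms: none
Why: Williamson etherification of the phenoxide installs the CH2 group that becomes C2, together with its 4-methoxyphenyl substituent.

Step 6
Reactants: 8 {2-bromo-4-methoxy-6-[(4-methoxybenzyl)oxy]phenyl}(3,5-dimethoxyphenyl)methanone
Product: 9 hydrazone of ketone 8 (C=N–NH2, geometry not defined)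
Conditions: N2H4·H2O (excess), AcOH (cat.), n-BuOH, 110 °C
Reagents that add atoms: hydrazine NN
Why: Hydrazone condensation; the ketone is twisted by its two ortho substituents, hence excess hydrazine and heat, which the aryl bromide and benzyl ether should tolerate.

Step 7
Reactants: 9 hydrazone of ketone 8
Product: 11 (2R,3S)-cis-4-bromo-3-(3,5-dimethoxyphenyl)-6-methoxy-2-(4-methoxyphenyl)-2,3-dihydrobenzofuran, via diaryldiazomethane 10 (not isolated)
Conditions: MnO2, CH2Cl2, 0 °C, filtration; then Rh2(PTAD)4 (1 mol %, its enantiomer chosen for 11), MeCN, 0 °C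
Reagents that add atoms: none
Why: MnO2 dehydrogenates the hydrazone to the diaryldiazomethane, whose rhodium carbene undergoes 1,5 C–H insertion into the electron-rich benzylic ether C–H bond (donor/donor carbene C–H insertion) to give the cis-dihydrobenzofuran; the chiral carboxylate ligands fix C3 and, cis to it, C2.

Step 8
Reactants: 11 (2R,3S)-cis-dihydrobenzofuran bromide
Product: 12 (2S,3S)-trans-4-bromo-3-(3,5-dimethoxyphenyl)-6-methoxy-2-(4-methoxyphenyl)-2,3-dihydrobenzofuran
Conditions: CF3CO2H (2 equiv), CH2Cl2 (dilute), 0 °C → rt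
Reagents that add atoms: none
Why: Acid-promoted epimerization: reversible heterolysis of the C2–O bond to a 4-methoxybenzylic cation and reclosure equilibrates C2 to the more stable trans isomer, while C3 is not touched and keeps the configuration from step 7.

Step 9
Reactants: 12 (2S,3S)-trans-dihydrobenzofuran bromide
Product: 13 (2S,3S)-trans-3-(3,5-dimethoxyphenyl)-6-methoxy-2-(4-methoxyphenyl)-4-(4,4,5,5-tetramethyl-1,3,2-dioxaborolan-2-yl)-2,3-dihydrobenzofuran
Conditions: B2pin2, Pd(dppf)Cl2 (5 mol %), KOAc, 1,4-dioxane, 90 °C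
Reagents that add atoms: bis(pinacolato)diboron CC1(C)OB(OC1(C)C)B1OC(C)(C)C(C)(C)O1
Why: Miyaura borylation of the aryl bromide through zerovalent palladium places boron on C4, the ring A carbon that no electrophilic substitution can reach.

Step 10
Reactants: 14 3-bromo-4-hydroxybenzaldehyde
Product: 15 2-bromo-4-formylphenyl pivalate
Conditions: t-BuCOCl, Et3N, DMAP (cat.), CH2Cl2, 0 °C → rt
Reagents that add atoms: pivaloyl chloride CC(C)(C)C(Cl)=O
Why: Acylation of the phenol; the pivalate weakens the donor power of the ring E oxygen (needed for the regiochemistry of step 14), survives the basic steps that follow, and later carries the leaving group in step 15.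

Step 11
Reactants: 15 2-bromo-4-formylphenyl pivalate
Product: 16 2-bromo-4-(1,3-dioxolan-2-yl)phenyl pivalate
Conditions: HOCH2CH2OH, p-TsOH (cat.), toluene, reflux (Dean–Stark)
Reagents that add atoms: ethylene glycol OCCO
Why: Acid-catalysed acetalization with azeotropic removal of water; the dioxolane shields the aldehyde from the oxidant of step 13 and from aryl-rhodium addition in step 15, and should be inert to BF3·OEt2 at low temperature.

Step 12
Reactants: 16 2-bromo-4-(1,3-dioxolan-2-yl)phenyl pivalate; 17 4-methoxystyrene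
Product: 18 (E)-4-(1,3-dioxolan-2-yl)-2-[2-(4-methoxyphenyl)ethenyl]phenyl pivalate
Conditions: Pd(OAc)2 (5 mol %), P(o-tol)3, Et3N, DMF, 100 °C
Reagents that add atoms: none
Why: Mizoroki–Heck reaction of the aryl bromide with the styrene gives the (E)-stilbene by syn insertion and syn β-hydride elimination.

Step 13
Reactants: 18 (E)-stilbene
Product: 19 4-(1,3-dioxolan-2-yl)-2-[(2S,3S)-3-(4-methoxyphenyl)oxiran-2-yl]phenyl pivalate
Conditions: L-fructose-derived Shi ketone (30 mol %), KHSO5 (as Oxone, 2KHSO5·KHSO4·K2SO4), K2CO3, Bu4NHSO4, MeCN/CH2(OMe)2/aq. Na2B4O7 buffer (pH 10.5), 0 °C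
Reagents that add atoms: potassium peroxymonosulfate [K+].[O-]S(=O)(=O)OO
Why: Shi epoxidation: the chiral dioxirane formed from the ketone transfers oxygen to the trans-alkene through a spiro transition state and sets both epoxide carbons S; the basic buffer protects the acid-sensitive 4-methoxyphenyl epoxide and the pivalate.

Step 14
Reactants: 13 dihydrobenzofuran boronate; 19 (S,S)-epoxide
Product: 20 2-{(1R,2S)-2-[2-((2S,3S)-6-methoxy-2-(4-methoxyphenyl)-4-(4,4,5,5-tetramethyl-1,3,2-dioxaborolan-2-yl)-2,3-dihydrobenzofuran-3-yl)-4,6-dimethoxyphenyl]-1-hydroxy-2-(4-methoxyphenyl)ethyl}-4-(1,3-dioxolan-2-yl)phenyl pivalate (ethyl C1 is Ca, C2 is Cd)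
Conditions: BF3·OEt2 (0.5 equiv), CH2Cl2, −78 °C, slow addition of 19 (1.3 equiv); Et3N quench
Reagents that add atoms: none
Why: Friedel–Crafts alkylation by Lewis-acid epoxide opening: the epoxide opens at the carbon bearing the 4-methoxyphenyl group (the better cation-stabilizing position, ring E being deactivated by its acyloxy group), ring B attacks through its carbon ortho to C3 and para to a methoxy group (ring A is tempered by the boryl group), and backside attack inverts this carbon so that Cd forms S, while the Ca–O bond is untouched and the Ca configuration is of no consequence.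

Step 15
Reactants: 20 boronate carbinol pivalate
Product: 23 ring-closed pentamethyl ether of the target bearing a free ring E phenol and the formyl group as its 1,3-dioxolane (C2 S, C3 S, Cd S, Ca R), via benzylic pivalate 21 (not isolated), via ortho-quinone methide 22 (not isolated)
Conditions: [Rh(OH)(cod)]2 (5 mol %), K3PO4 (3 equiv), 1,4-dioxane/H2O (10:1), 60 °C
Reagents that add atoms: none
Why: Proposed new method: K3PO4 deprotonates the Ca hydroxyl, the pivaloyl group migrates from the ring E oxygen to the Ca oxygen through a six-membered tetrahedral intermediate, and the freed phenoxide expels pivalate to give the ortho-quinone methide, while the C4 boronate transmetalates to the rhodium hydroxide to give an aryl complex of monovalent rhodium. The aryl group then adds 1,4 to the quinone methide at Ca, ring E rearomatizes as its rhodium phenoxide, and hydrolysis returns the rhodium hydroxide. The closest known reaction types are the intermolecular rhodium-catalysed addition of arylboron reagents to ortho-quinone methides formed in situ and the acyl-shift route to ortho-quinone methides from ortho-acyloxybenzyl alkoxides; new is their union in an intramolecular ring closure. The seven-membered ring closes in the 7-exo-trig mode. The new stereocentre Ca is controlled by Cd, because the transition state that keeps the 4-methoxyphenyl group on Cd and ring E on Ca both pseudo-equatorial places them trans. The step needs ring closure to outrun protodeboronation and tautomerization of the quinone methide to a stilbene, which the ortho placement of the C3 and Cd arms on ring B (holding C4 next to Ca) and the electron-neutral, acetal-bearing ring E should secure.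

Step 16
Reactants: 23 ring-closed dioxolane
Product: 24 vitisinol B pentamethyl ether (ring E phenol and formyl group free)
Conditions: 1 M HCl, THF, rt
Reagents that add atoms: water O
Why: Acid-catalysed acetal hydrolysis; a dioxolane para to a free phenol is cleaved by mild aqueous acid that leaves the aryl methyl ethers and the dihydrobenzofuran intact.

Step 17
Reactants: 24 vitisinol B pentamethyl ether
Product: 25 vitisinol B
Conditions: BBr3 (excess), CH2Cl2, −78 °C → rt; then H2O
Reagents that add atoms: none
Why: BBr3 cleavage of the five aryl methyl ethers (Lewis-acid ether cleavage); the stereocentres are benzylic C–H centres locked in the fused ring system and are not expected to epimerize.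

**Compound list**

1 | 1-bromo-3,5-dimethoxybenzene | COc1cc(Br)cc(OC)c1 | starting material
2 | 2-bromo-4,6-dimethoxybenzaldehyde | COc1cc(Br)c(C=O)c(OC)c1 | intermediate
3 | (3,5-dimethoxyphenyl)magnesium bromide | COc1cc(OC)cc([Mg]Br)c1 | intermediate
4 | (2-bromo-4,6-dimethoxyphenyl)(3,5-dimethoxyphenyl)methanol, racemic | COc1cc(OC)cc(C(O)c2c(Br)cc(OC)cc2OC)c1 | intermediate
5 | (2-bromo-4,6-dimethoxyphenyl)(3,5-dimethoxyphenyl)methanone | COc1cc(OC)cc(C(=O)c2c(Br)cc(OC)cc2OC)c1 | intermediate
6 | (2-bromo-6-hydroxy-4-methoxyphenyl)(3,5-dimethoxyphenyl)methanone | COc1cc(OC)cc(C(=O)c2c(Br)cc(OC)cc2O)c1 | intermediate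
7 | 4-methoxybenzyl chloride | COc1ccc(CCl)cc1 | starting material
8 | {2-bromo-4-methoxy-6-[(4-methoxybenzyl)oxy]phenyl}(3,5-dimethoxyphenyl)methanone | COc1ccc(COc2cc(OC)cc(Br)c2C(=O)c2cc(OC)cc(OC)c2)cc1 | intermediate
9 | hydrazone of ketone 8 | COc1ccc(COc2cc(OC)cc(Br)c2C(=NN)c2cc(OC)cc(OC)c2)cc1 | intermediate
10 | 1-bromo-2-[diazo(3,5-dimethoxyphenyl)methyl]-5-methoxy-3-[(4-methoxybenzyl)oxy]benzene | COc1ccc(COc2cc(OC)cc(Br)c2C(=[N+]=[N-])c2cc(OC)cc(OC)c2)cc1 | intermediate
11 | (2R,3S)-cis-4-bromo-3-(3,5-dimethoxyphenyl)-6-methoxy-2-(4-methoxyphenyl)-2,3-dihydrobenzofuran | Brc1cc(OC)cc2c1[C@H](c1cc(OC)cc(OC)c1)[C@H](c1ccc(OC)cc1)O2 | intermediate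
12 | (2S,3S)-trans-4-bromo-3-(3,5-dimethoxyphenyl)-6-methoxy-2-(4-methoxyphenyl)-2,3-dihydrobenzofuran | Brc1cc(OC)cc2c1[C@H](c1cc(OC)cc(OC)c1)[C@@H](c1ccc(OC)cc1)O2 | intermediate
13 | (2S,3S)-trans-3-(3,5-dimethoxyphenyl)-6-methoxy-2-(4-methoxyphenyl)-4-(4,4,5,5-tetramethyl-1,3,2-dioxaborolan-2-yl)-2,3-dihydrobenzofuran | CC1(C)OB(OC1(C)C)c1cc(OC)cc2c1[C@H](c1cc(OC)cc(OC)c1)[C@@H](c1ccc(OC)cc1)O2 | intermediate
14 | 3-bromo-4-hydroxybenzaldehyde | O=Cc1ccc(O)c(Br)c1 | starting material
15 | 2-bromo-4-formylphenyl pivalate | CC(C)(C)C(=O)Oc1ccc(C=O)cc1Br | intermediate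
16 | 2-bromo-4-(1,3-dioxolan-2-yl)phenyl pivalate | CC(C)(C)C(=O)Oc1ccc(C2OCCO2)cc1Br | intermediate
17 | 4-methoxystyrene | C=Cc1ccc(OC)cc1 | starting material
18 | (E)-4-(1,3-dioxolan-2-yl)-2-[2-(4-methoxyphenyl)ethenyl]phenyl pivalate | COc1ccc(/C=C/c2cc(C3OCCO3)ccc2OC(=O)C(C)(C)C)cc1 | intermediate
19 | 4-(1,3-dioxolan-2-yl)-2-[(2S,3S)-3-(4-methoxyphenyl)oxiran-2-yl]phenyl pivalate | COc1ccc(cc1)[C@@H]1O[C@H]1c1cc(C2OCCO2)ccc1OC(=O)C(C)(C)C | intermediate
20 | boronate 13 alkylated on ring B (carbon ortho to C3) by the chain Cd(H)(4-methoxyphenyl)–Ca(H)(OH)–[5-(1,3-dioxolan-2-yl)-2-(pivaloyloxy)phenyl]; Cd S, Ca R | CC1(C)OB(OC1(C)C)c1cc(OC)cc2c1[C@H](c1cc(OC)cc(OC)c1[C@@H]([C@@H](O)c1cc(C3OCCO3)ccc1OC(=O)C(C)(C)C)c1ccc(OC)cc1)[C@@H](c1ccc(OC)cc1)O2 | intermediate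
21 | isomer of 20 with the pivaloyl group on the Ca oxygen and a free ring E phenol | CC1(C)OB(OC1(C)C)c1cc(OC)cc2c1[C@H](c1cc(OC)cc(OC)c1[C@@H]([C@@H](OC(=O)C(C)(C)C)c1cc(C3OCCO3)ccc1O)c1ccc(OC)cc1)[C@@H](c1ccc(OC)cc1)O2 | intermediate
22 | (E)-ortho-quinone methide: ring E as a 6-alkylidenecyclohexa-2,4-dienone with exocyclic C=Ca, Cd S, boronate still on C4 | CC1(C)OB(OC1(C)C)c1cc(OC)cc2c1[C@H](c1cc(OC)cc(OC)c1[C@@H](/C=C3\C=C(C4OCCO4)C=CC3=O)c1ccc(OC)cc1)[C@@H](c1ccc(OC)cc1)O2 | intermediate
23 | ring-closed pentamethyl ether of the target, ring E phenol free, formyl group as 1,3-dioxolane (C2 S, C3 S, Cd S, Ca R) | Oc1ccc(C2OCCO2)cc1[C@H]1c2cc(OC)cc3c2[C@H](c2cc(OC)cc(OC)c2[C@@H]1c1ccc(OC)cc1)[C@@H](c1ccc(OC)cc1)O3 | intermediate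
24 | vitisinol B pentamethyl ether (ring E phenol and formyl group free) | O=Cc1ccc(O)c(c1)[C@H]1c2cc(OC)cc3c2[C@H](c2cc(OC)cc(OC)c2[C@@H]1c1ccc(OC)cc1)[C@@H](c1ccc(OC)cc1)O3 | intermediate
25 | vitisinol B | O=Cc1ccc(O)c([C@H]2c3cc(O)cc4c3[C@H](c3cc(O)cc(O)c3[C@@H]2c2ccc(O)cc2)[C@@H](c2ccc(O)cc2)O4)c1 | target

**Step count and risks**

Total steps: 17. Longest linear sequence: 13 (steps 1–9, then 14–17).

Steps most likely to fail:

1. Step 15. Protonolysis of the aryl–rhodium bond (net protodeboronation) or base-induced tautomerization of the quinone methide to a triarylethylene, which would erase Cd, could outpace ring closure, and facial selectivity at Ca could be poor. The fallback makes the Ca–C4 bond by Suzuki–Miyaura coupling and closes the seven-membered ring at Cd by a Friedel–Crafts reaction. It sets out from stilbene 18 and boronate 13 and comes back at 24. Stilbene 18 is brominated (Br2, CH2Cl2) to the dibromide F1, and DBU removes HBr to give the α-bromostilbene F2 with bromine on the carbon that bears ring E. Coupling of F2 with 13 (Pd(PPh3)4, K2CO3, dioxane/H2O) should give the triarylethylene F3. CF3CO2H in wet CH2Cl2 should protonate the alkene at Ca, ring B should capture the 4-methoxybenzylic cation at Cd (the acid-promoted closure known for 4-styryl-3-aryl-dihydrobenzofurans), and the dioxolane should hydrolyse, giving the ring-closed aldehyde pivalate F4. K2CO3 in MeOH then removes the pivalate to give 24. Ca and Cd would then be set under thermodynamic control by the dihydrobenzofuran centres.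

2. Step 14. The epoxide could be attacked by the wrong arene carbon (the ring B carbon between the methoxy groups, or ring A), the opened epoxide could undergo semipinacol (Meinwald) rearrangement before capture, and a free benzylic cation could erode the inversion at Cd. The fallback replaces the Friedel–Crafts reaction by an organometallic opening; it sets out from 13 and comes back at 20. Iodination of 13 (N-iodosuccinimide, MeCN, 0 °C) should give the ring B iodide F5, whose position can be proven before the fragments are joined. Iodine–magnesium exchange (iPrMgCl·LiCl, THF, −40 °C, which a pinacol boronate tolerates) gives the arylmagnesium chloride F6. CuI-catalysed opening of epoxide 19 at the 4-methoxybenzylic carbon with inversion then gives 20.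

3. Step 6. Hydrazine may fail to add to the twisted, di-ortho-substituted ketone. The fallback runs the condensation before the etherification; it sets out from 6 and comes back at 9. In 6 the carbonyl is hydrogen-bonded and coplanar with ring A, so N2H4·H2O in refluxing EtOH should give the hydroxy hydrazone F7. O-Alkylation of its phenoxide with 7 (Cs2CO3, DMF, rt) then gives 9.

**Further compounds**

F1 | step 15 | 4-(1,3-dioxolan-2-yl)-2-[1,2-dibromo-2-(4-methoxyphenyl)ethyl]phenyl pivalate (diastereomer mixture) | COc1ccc(C(Br)C(Br)c2cc(C3OCCO3)ccc2OC(=O)C(C)(C)C)cc1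
F2 | step 15 | 2-[1-bromo-2-(4-methoxyphenyl)ethenyl]-4-(1,3-dioxolan-2-yl)phenyl pivalate (alkene geometry not defined) | COc1ccc(C=C(Br)c2cc(C3OCCO3)ccc2OC(=O)C(C)(C)C)cc1
F3 | step 15 | triarylethylene: C4 of the (2S,3S)-dihydrobenzofuran bonded to the alkene carbon that bears ring E (pivalate, dioxolane), other alkene carbon bearing 4-methoxyphenyl | COc1ccc(C=C(c2cc(C3OCCO3)ccc2OC(=O)C(C)(C)C)c2cc(OC)cc3c2[C@H](c2cc(OC)cc(OC)c2)[C@@H](c2ccc(OC)cc2)O3)cc1
F4 | step 15 | ring E pivalate of 24 | CC(C)(C)C(=O)Oc1ccc(C=O)cc1[C@H]1c2cc(OC)cc3c2[C@H](c2cc(OC)cc(OC)c2[C@@H]1c1ccc(OC)cc1)[C@@H](c1ccc(OC)cc1)O3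
F5 | step 14 | boronate 13 iodinated on ring B at the carbon ortho to C3 | CC1(C)OB(OC1(C)C)c1cc(OC)cc2c1[C@H](c1cc(OC)cc(OC)c1I)[C@@H](c1ccc(OC)cc1)O2
F6 | step 14 | arylmagnesium chloride from F5 | CC1(C)OB(OC1(C)C)c1cc(OC)cc2c1[C@H](c1cc(OC)cc(OC)c1[Mg]Cl)[C@@H](c1ccc(OC)cc1)O2
F7 | step 6 | hydrazone of hydroxy ketone 6 | COc1cc(OC)cc(C(=NN)c2c(Br)cc(OC)cc2O)c1
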